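The route cuts the bond between the benzylic carbon C-beta and C1 of ring B (the catechol ring). The C(=O)–C-alpha(OH)–C-beta chain of the target is C1–C3 of (R)-malic acid, and its C4 carboxyl is traded for ring B. A nickel-catalysed electroreductive decarboxylative arylation joins the primary C-beta radical to a protected 4-iodocatechol in one operation, next to the untouched C-alpha stereocentre. The precursor is the N-hydroxyphthalimide ester of malic acid acetonide, a 1,3-dioxolan-4-one that masks the alpha-hydroxy acid. Afterwards the lactone is opened to a Weinreb amide, silylated, used to acylate a lithiated prenylresorcinol (ring A) and deprotected.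

Key step: step 5

Remark: the target SMILES encodes the (R) configuration at C-alpha; this is the configuration and spatial arrangement of (R)-malic acid, which is carried through without inversion.

Step 1
Reactants: 1 (R)-malic acid
Product: 2 2-[(4R)-2,2-dimethyl-5-oxo-1,3-dioxolan-4-yl]acetic acid
Conditions: 2,2-dimethoxypropane, p-TsOH·H2O (cat.), rt
Reagents that add atoms: 2,2-dimethoxypropane, COC(C)(C)OC
Why: Acid-catalysed transacetalisation (acetonide formation) should close the five-membered dioxolanone on the alpha-hydroxy acid in preference to the six-membered ring on the distal carboxyl, which stays free, and the stereocentre is not touched.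

Step 2
Reactants: 2 2-[(4R)-2,2-dimethyl-5-oxo-1,3-dioxolan-4-yl]acetic acid
Product: 3 1,3-dioxoisoindolin-2-yl 2-[(4R)-2,2-dimethyl-5-oxo-1,3-dioxolan-4-yl]acetate
Conditions: N-hydroxyphthalimide, DIC, DMAP (cat.), CH2Cl2, 0 °C to rt
Reagents that add atoms: N-hydroxyphthalimide, O=C1c2ccccc2C(=O)N1O
Why: Steglich-type carbodiimide esterification should acylate N-hydroxyphthalimide with the free carboxyl while the dioxolanone, which has no free OH, stays closed.

Step 3
Reactants: 4 catechol
Product: 5 1,2-bis(methoxymethoxy)benzene
Conditions: MOMCl, i-Pr2NEt, CH2Cl2, 0 °C to rt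
Reagents that add atoms: chloromethyl methyl ether (MOMCl), COCCl
Why: Base-mediated O-alkylation with the alpha-chloro ether (Williamson-type acetal formation) should protect both phenols as MOM ethers, which tolerate reductive nickel catalysis and organometallic reagents and come off under mild acid.

Step 4
Reactants: 5 1,2-bis(methoxymethoxy)benzene
Product: 6 4-iodo-1,2-bis(methoxymethoxy)benzene
Conditions: NIS (1.0 equiv), TFA (cat.), MeCN, 0 °C to rt
Reagents that add atoms: N-iodosuccinimide, O=C1CCC(=O)N1I
Why: Electrophilic aromatic iodination should go para to an acetal oxygen at the equivalent C4/C5 positions, and the anhydrous medium with only catalytic acid should spare the MOM groups.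

Step 5
Reactants: 3 1,3-dioxoisoindolin-2-yl 2-[(4R)-2,2-dimethyl-5-oxo-1,3-dioxolan-4-yl]acetate; 6 4-iodo-1,2-bis(methoxymethoxy)benzene
Product: 7 (5R)-5-[3,4-bis(methoxymethoxy)benzyl]-2,2-dimethyl-1,3-dioxolan-4-one
Conditions: 3 (1.5 equiv), NiCl2·6H2O (20 mol%), 2,2'-bipyridine (20 mol%), AgNO3 (0.3 equiv), NMP, Mg anode, RVC cathode, undivided cell, constant current (ca. 2.5 F/mol), rt
Reagents that add atoms: none
Why: At the cathode the divalent nickel–bipyridine complex is reduced to low-valent nickel, which inserts into the C–I bond of 6, while single-electron transfer to 3 releases phthalimide anion and CO2 and leaves a primary radical at C-beta; the arylnickel species captures this radical and reductive elimination from the resulting trivalent aryl(alkyl)nickel forms the C-beta–C1 (ring B) bond, with the Mg anode as electron source and silver plated from AgNO3 keeping the cathode active. The closest known reaction type is the nickel-catalysed electrochemical decarboxylative arylation of N-hydroxyphthalimide esters of primary carboxylic acids with aryl halides, established on aspartate- and glutamate-derived esters. No ring is closed and no stereocentre is created: C-alpha sits beside the radical carbon but never carries spin or charge, so the (R) configuration brought in from malic acid should pass through unchanged. The step needs chemoselectivity for radical capture by nickel over hydrogen abstraction, dimerisation, 1,2-acyl migration to C-beta and beta-oxygen elimination. The dioxolanone should secure this: its carbonyl is an ester-type carbonyl that migrates far more slowly than a ketone would (the reason for coupling before ring A is attached), and the beta-oxygen is an acetal oxygen held in the ring, a poor leaving group from an alkylnickel. The MOM acetals and the lactone should be inert at the mild potential, and 3 is used in excess because its direct reduction is the expected main loss channel.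

Step 6
Reactants: 7 (5R)-5-[3,4-bis(methoxymethoxy)benzyl]-2,2-dimethyl-1,3-dioxolan-4-one
Product: 8 (2R)-3-[3,4-bis(methoxymethoxy)phenyl]-2-hydroxy-N-methoxy-N-methylpropanamide
Conditions: MeNHOMe·HCl, AlMe3, CH2Cl2, 0 °C to rt; aq. potassium sodium tartrate
Reagents that add atoms: N,O-dimethylhydroxylamine hydrochloride, CNOC.Cl
Why: Weinreb aminolysis by the aluminium amide formed in situ should open the activated lactone at its carbonyl, with the hemiketal so released shedding acetone on work-up, under Lewis-acidic, non-basic conditions that should not epimerise C-alpha.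

Step 7
Reactants: 8 (2R)-3-[3,4-bis(methoxymethoxy)phenyl]-2-hydroxy-N-methoxy-N-methylpropanamide
Product: 9 (2R)-3-[3,4-bis(methoxymethoxy)phenyl]-N-methoxy-N-methyl-2-(triethylsilyloxy)propanamide
Conditions: TESCl, imidazole, DMF, 0 °C to rt
Reagents that add atoms: chlorotriethylsilane, CC[Si](Cl)(CC)CC
Why: Imidazole-promoted silylation of the secondary alcohol should give the triethylsilyl ether, which removes the acidic OH before organolithium addition and is cleaved later by the same mild acid as the MOM ethers.

Step 8
Reactants: 10 resorcinol
Product: 11 1,3-bis(methoxymethoxy)benzene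
Conditions: MOMCl, i-Pr2NEt, CH2Cl2, 0 °C to rt
Reagents that add atoms: chloromethyl methyl ether (MOMCl), COCCl
Why: Base-mediated O-alkylation (Williamson-type acetal formation) should give the bis-MOM ether, whose acetal oxygens later direct both metalations of ring A.

Step 9
Reactants: 11 1,3-bis(methoxymethoxy)benzene; 12 prenyl bromide (1-bromo-3-methylbut-2-ene)
Product: 14 1,3-bis(methoxymethoxy)-2-(3-methylbut-2-en-1-yl)benzene, via 2-lithio arene 13 (not isolated)
Conditions: n-BuLi, THF, 0 °C to rt; then CuI (cat.), 12, −78 °C to rt
Reagents that add atoms: none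
Why: Directed ortho-metalation should lithiate C2 between the two acetal oxygens, and copper-catalysed SN2 allylation of the aryllithium at the primary carbon of 12 should give the linear prenyl arene.

Step 10
Reactants: 14 1,3-bis(methoxymethoxy)-2-(3-methylbut-2-en-1-yl)benzene; 9 (2R)-3-[3,4-bis(methoxymethoxy)phenyl]-N-methoxy-N-methyl-2-(triethylsilyloxy)propanamide
Product: 17 (2R)-1-[2,4-bis(methoxymethoxy)-3-(3-methylbut-2-en-1-yl)phenyl]-3-[3,4-bis(methoxymethoxy)phenyl]-2-(triethylsilyloxy)propan-1-one, via 4-lithio arene 15 (not isolated), via lithium hemiaminal adduct 16 (not isolated)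
Conditions: 14 (1.5 equiv), n-BuLi (1.4 equiv), THF, 0 °C; then 9 (1.0 equiv), −78 to −30 °C; aq. NH4Cl
Reagents that add atoms: none
Why: Directed ortho-metalation of 14 at C4 (the only ring position still next to an acetal oxygen) followed by Weinreb ketone synthesis should give the aryl ketone, since chelated adduct 16 should hold until the quench and so prevent both over-addition and enolisation at C-alpha.

Step 11
Reactants: 17 (2R)-1-[2,4-bis(methoxymethoxy)-3-(3-methylbut-2-en-1-yl)phenyl]-3-[3,4-bis(methoxymethoxy)phenyl]-2-(triethylsilyloxy)propan-1-one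
Product: 18 (2R)-1-[2,4-dihydroxy-3-(3-methylbut-2-en-1-yl)phenyl]-3-(3,4-dihydroxyphenyl)-2-hydroxypropan-1-one
Conditions: HCl (3 M aq.), MeOH, degassed, rt to 40 °C
Reagents that add atoms: none
Why: Acid-catalysed acetal exchange with methanol should remove the four aryl MOM groups while the triethylsilyl ether hydrolyses in the same pot, and the low temperature and short exposure are chosen to spare the prenyl double bond and the alpha-ketol stereocentre.

Compound list

1 | (R)-malic acid, (2R)-2-hydroxybutanedioic acid | OC(=O)[C@H](O)CC(=O)O | starting material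
2 | 2-[(4R)-2,2-dimethyl-5-oxo-1,3-dioxolan-4-yl]acetic acid | CC1(C)OC(=O)[C@@H](CC(=O)O)O1 | intermediate
3 | 1,3-dioxoisoindolin-2-yl 2-[(4R)-2,2-dimethyl-5-oxo-1,3-dioxolan-4-yl]acetate | CC1(C)OC(=O)[C@@H](CC(=O)ON2C(=O)c3ccccc3C2=O)O1 | intermediate
4 | catechol | Oc1ccccc1O | starting material
5 | 1,2-bis(methoxymethoxy)benzene | COCOc1ccccc1OCOC | intermediate
6 | 4-iodo-1,2-bis(methoxymethoxy)benzene | COCOc1ccc(I)cc1OCOC | intermediate
7 | (5R)-5-[3,4-bis(methoxymethoxy)benzyl]-2,2-dimethyl-1,3-dioxolan-4-one | CC1(C)OC(=O)[C@@H](Cc2ccc(OCOC)c(OCOC)c2)O1 | intermediate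
8 | (2R)-3-[3,4-bis(methoxymethoxy)phenyl]-2-hydroxy-N-methoxy-N-methylpropanamide | CON(C)C(=O)[C@H](O)Cc1ccc(OCOC)c(OCOC)c1 | intermediate
9 | (2R)-3-[3,4-bis(methoxymethoxy)phenyl]-N-methoxy-N-methyl-2-(triethylsilyloxy)propanamide | CON(C)C(=O)[C@H](O[Si](CC)(CC)CC)Cc1ccc(OCOC)c(OCOC)c1 | intermediate
10 | resorcinol | Oc1cccc(O)c1 | starting material
11 | 1,3-bis(methoxymethoxy)benzene | COCOc1cccc(OCOC)c1 | intermediate
12 | prenyl bromide (1-bromo-3-methylbut-2-ene) | CC(C)=CCBr | starting material
13 | [2,6-bis(methoxymethoxy)phenyl]lithium (2-lithio arene, not isolated) | [Li]c1c(OCOC)cccc1OCOC | intermediate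
14 | 1,3-bis(methoxymethoxy)-2-(3-methylbut-2-en-1-yl)benzene | COCOc1cccc(OCOC)c1CC=C(C)C | intermediate
15 | [2,4-bis(methoxymethoxy)-3-(3-methylbut-2-en-1-yl)phenyl]lithium (4-lithio arene, not isolated) | [Li]c1ccc(OCOC)c(CC=C(C)C)c1OCOC | intermediate
16 | lithium (2R)-1-[2,4-bis(methoxymethoxy)-3-(3-methylbut-2-en-1-yl)phenyl]-3-[3,4-bis(methoxymethoxy)phenyl]-1-[methoxy(methyl)amino]-2-(triethylsilyloxy)propan-1-olate (hemiaminal adduct, C1 configuration undefined, not isolated) | CON(C)C(O[Li])(c1ccc(OCOC)c(CC=C(C)C)c1OCOC)[C@H](O[Si](CC)(CC)CC)Cc1ccc(OCOC)c(OCOC)c1 | intermediate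
17 | (2R)-1-[2,4-bis(methoxymethoxy)-3-(3-methylbut-2-en-1-yl)phenyl]-3-[3,4-bis(methoxymethoxy)phenyl]-2-(triethylsilyloxy)propan-1-one | CC(C)=CCc1c(OCOC)ccc(C(=O)[C@H](O[Si](CC)(CC)CC)Cc2ccc(OCOC)c(OCOC)c2)c1OCOC | intermediate
18 | (2R)-1-[2,4-dihydroxy-3-(3-methylbut-2-en-1-yl)phenyl]-3-(3,4-dihydroxyphenyl)-2-hydroxypropan-1-one (CNP0408242.1) | CC(C)=CCc1c(O)ccc(C(=O)[C@H](O)Cc2ccc(O)c(O)c2)c1O | target

Total step count: 11.
Longest linear sequence: 7 steps (steps 1, 2, 5, 6, 7, 10, 11 from (R)-malic acid; the catechol branch through steps 3, 4, 5, 6, 7, 10, 11 is equally long).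

Steps most likely to fail

Step 5. The ester may fragment reductively at the cathode before nickel has engaged the iodide, so that the C-beta radical is capped by hydrogen or dimerises. Oxidative addition to the electron-rich iodide may also be slow enough for protodeiodination to compete. The fallback removes the electrode and replaces cross-electrophile coupling by a nucleophile–electrophile coupling. It sets out from iodide 6: direct zinc insertion (Zn dust, LiCl, THF, 50 °C) should give [3,4-bis(methoxymethoxy)phenyl]zinc iodide F1. F1 is then coupled with ester 3 in a thermal decarboxylative Negishi-type arylation (NiCl2(dme), 4,4'-di-tert-butyl-2,2'-bipyridine, THF–DMF, rt). The fallback returns to the route at 7.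

Step 10. n-BuLi may deprotonate the doubly activated benzylic–allylic CH2 of the prenyl group (lateral metalation) instead of the ring. This would lower the amount of aryl nucleophile, could shift the double bond, and would leave butyllithium free to attack the amide. The fallback replaces deprotonation by halogen–metal exchange. It sets out from 14: NBS in MeCN at 0 °C in the dark should brominate the strongly activated ring para to one acetal oxygen faster than it attacks the trisubstituted alkene. This should give 1-bromo-2,4-bis(methoxymethoxy)-3-(3-methylbut-2-en-1-yl)benzene F2. Bromine–lithium exchange (t-BuLi, 2 equiv, THF, −78 °C), which outruns any deprotonation, should then deliver aryllithium 15, where the route is rejoined.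

Step 11. During the exposure needed to cleave four acetals, a freed ortho-phenol or methanol may add across the prenyl double bond (chroman formation or Markovnikov solvolysis). Acid-catalysed enolisation may also erode the alpha-ketol stereocentre. The fallback avoids free Brønsted acid and splits the deprotection into acetal-to-silyl exchange and fluoride cleavage. It sets out from 17: TESOTf with 2,2'-bipyridyl in MeCN should convert the four aryl MOM ethers directly into aryl triethylsilyl ethers. This should give (2R)-1-[3-(3-methylbut-2-en-1-yl)-2,4-bis(triethylsilyloxy)phenyl]-3-[3,4-bis(triethylsilyloxy)phenyl]-2-(triethylsilyloxy)propan-1-one F3. Buffered fluoride (HF·pyridine, pyridine, THF, 0 °C) should then remove all five silyl groups and return to the route at 18.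

Further compounds

F1 | step 5 | [3,4-bis(methoxymethoxy)phenyl]zinc iodide | COCOc1ccc([Zn]I)cc1OCOC
F2 | step 10 | 1-bromo-2,4-bis(methoxymethoxy)-3-(3-methylbut-2-en-1-yl)benzene | COCOc1ccc(Br)c(OCOC)c1CC=C(C)C
F3 | step 11 | (2R)-1-[3-(3-methylbut-2-en-1-yl)-2,4-bis(triethylsilyloxy)phenyl]-3-[3,4-bis(triethylsilyloxy)phenyl]-2-(triethylsilyloxy)propan-1-one | CC(C)=CCc1c(O[Si](CC)(CC)CC)ccc(C(=O)[C@H](O[Si](CC)(CC)CC)Cc2ccc(O[Si](CC)(CC)CC)c(O[Si](CC)(CC)CC)c2)c1O[Si](CC)(CC)CC
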